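## Analysis of the target

- The target is a 2,3-dihydrobenzofuran whose benzene ring A (C3a, C4 to C7, C7a) carries no hydrogen. Hydroxyl groups at C4 and C6 flank a 2-methylpropanoyl group at C5. C7 is joined through one methylene carbon to C3' of a 6-ethyl-4-hydroxy-5-methyl-2-pyrone (ring C). C3a–C3 and C7a–O1 belong to the dihydrofuran ring B.
- There is one stereocentre, C2 (R), which bears the isopropenyl group and the ring oxygen O1. With no second stereocentre to relay from, it must be set by absolute control and then left alone.
- The C2–O1 bond is an allylic aryl ether next to a 1,1-disubstituted alkene. Protic or strong Lewis acid can ionise it or hydrate the alkene, and hydrogenation would saturate the alkene.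
- The acylphloroglucinol nucleus is electron-rich and easily oxidised. The 4-hydroxy-2-pyrone is acidic and a carbon nucleophile at C3', so it cannot be carried through organometallic steps.
- The difficulty lies in ring A. Three oxygens stand meta to one another and must end up different (O1 in ring B, O4 and O6 free), and four carbon substituents must be placed without regiochemical doubt.
- The strategy rests on one feature. C7a, which bears O1, is para to the C5 carbonyl carbon and meta to C4 and C6. A fluorine at C7a is therefore activated for displacement by an oxygen nucleophile once the C5 ketone is present. A 5-fluororesorcinol holds the three heteroatom positions already differentiated: fluorine for O1, the two hydroxyls for O4 and O6.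

## Retrosynthetic reasoning

**Methylene bridge.** Target 25 is cut at both bonds of the bridging carbon, C7–CH2 and CH2–C3', to give diphenol 18, pyrone 22 and a one-carbon iminium electrophile. This is done last because 22 is acidic and would not survive the basic and organometallic steps. C7 of 18 is the only unsubstituted position of ring A, so no regiochemistry has to be controlled. Forward, 22 is aminomethylated at C3' to 23, which loses its amine to give the acceptor 24, and C7 of 18 adds.

**Pyrone.** Ring C of 22 is cut at C3'... more precisely at C4–C5 and O1–C2 of the pyrone, back to silyl enol ether 20 and malonyl dichloride 21. Compound 20 comes from 3-pentanone 19, whose carbonyl carbon and one α-carbon become C6 and C5 with their ethyl and methyl groups in place.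

**Phenol protection and alkene.** Diphenol 18 is traced to its bis(methoxymethyl) ether 16. The alkene of 16 is traced to tertiary alcohol 15, and 15 to its benzyloxymethyl ether 14. The alkene appears only after the hydrogenolysis and after all organolithium and Lewis-acid steps. The phenol acetals are taken off afterwards without protic acid.

**Ring B (key disconnection).** Compound 14 is cut at C7a–O1 to fluoro alcohol 12. Cutting here, and not at O1–C2, means the stereocentre is only a spectator alkoxide carbon and keeps its configuration. It also means O4 and O6 can carry the same protecting group, since fluorine stands in for O1. Forward, the secondary alkoxide must attack C7a and nothing else. The tertiary oxygen is therefore blocked as an acetal. A silyl ether there could migrate to the neighbouring alkoxide and free the tertiary oxygen for a six-membered closure; an acetal cannot.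

**Acyl group.** Compound 12 is cut at C5–C(=O) to aryl bromide 9 and Weinreb amide 10. The ketone is brought in at its final oxidation level and after the side chain. The aryl anion chemistry that attaches the side chain would not tolerate a ketone. A benzylic carbinol would later have to be oxidised next to the free secondary hydroxyl, which is hard to secure for a doubly ortho-substituted carbinol. The bromine of 9 holds the future C5.

**Side chain.** Compound 9 is cut at C3–C3a to bromofluoroarene 7, as its aryllithium 8, and epoxide 3. The carbon–carbon bond is made at the unsubstituted epoxide carbon, so the stereocentre arrives ready-made and is not touched.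

**Arene and epoxide.** Compound 7 goes back through lithiation of bis-acetal 5 between its two oxygens (aryllithium 6) to 5-fluororesorcinol 4. Epoxide 3 goes back through tertiary alcohol 2 to methyl (R)-glycidate 1. The CIP order at the stereocentre is the same in 1, 2, 3, 9, 12 and 14, so (R) in 1 gives (R) at C2 of 25.

## Alternatives that were turned down

**Alternative 1:** Rings A and B are disconnected together, at C6–C7, C3a–C7a and C5–C6. The precursor would be a four-membered enone tethered through C3, C2 and O1 to an alkynyl ether that already carries the pyronylmethyl group.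
- Forward key step: irradiation opens the four-membered ring to a vinylketene, which adds to the tethered alkyne. The new four-membered ring opens and closes in a 6π fashion to the phenol A1, the 4-ethoxy-6-hydroxy dihydrobenzofuran with the pyrone as its methyl ether and the tertiary oxygen silylated.
- For it: three carbon–carbon bonds and two rings form in one operation, the tether fixes the substitution pattern, and the pyrone side chain is already attached. On convergence it is stronger than the chosen route.
- Against it: A1 has hydrogen at C5, so the isobutyryl group must be put in late by Friedel–Crafts or Fries chemistry beside a silyl ether and a pyrone. O4 emerges as an ethyl ether and the pyrone as a methyl ether, and their cleavage needs boron-halide-type reagents near the acid-labile C2–O1 bond. The photosubstrate joins an alkynyl ether of a hindered secondary alcohol to a 2-pyrone, itself a photoactive chromophore, and takes many steps to assemble.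
- Comparison: the chosen route builds only one ring in its key step, but the C5 acyl group and removable acetals on O4 and O6 are in place at that point, and each step is an ordinary ionic reaction.

**Alternative 2:** Ring C is disconnected at C3'–C4' and O1'–C2' together with the ester bond to O6. The pyrone would be grown on a lactone fused across O6 and C7 that already contains the bridge carbon.
- Forward key step: a thermally released acylketene adds across the silyl ketene acetal of that lactone, and the resulting orthoester collapses with loss of the C6 phenoxide to give A2, the 4-O-methoxymethyl ether of the target.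
- For it: the bridge carbon is fixed before the pyrone exists, so no one-carbon electrophile is needed and symmetrical bis-adducts cannot form. O6 is released in the same step. On these points it is stronger than the chosen final step.
- Against it: the fused lactone has to be built on the fully substituted ring A, by adding three carbons at C7 and lactonising, which costs more steps than the whole endgame chosen here. The ketene acetal must be formed beside the enolisable isobutyryl ketone. The orthoester can also collapse by losing the silyloxy group, giving a 4-pyranone.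
- Comparison: the chosen route makes pyrone 22 separately in two steps and joins it in one. It accepts the risk of bis-adducts in exchange for step economy.

**Alternative 3:** C6–O and C5–C(=O) are disconnected together, through an aryne across C5–C6 of a dihydrobenzofuran that already has ring B, the isopropenyl group and the protected O4.
- Forward key step: fluoride generates the aryne. The carboxylic acid corresponding to the acyl group adds with oxygen at C6, distal to the C4 alkoxy group, and the C5 anion captures the acyl group to give A3, the 6-hydroxy-4-(methoxymethoxy) ketone.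
- For it: two adjacent substituents arrive in one step with regiochemistry predicted by the neighbouring alkoxy group, and O4 and O6 come out differentiated without extra protecting-group steps. Here it is stronger than the chosen route.
- Against it: the step closes no ring, so ring B and C2 must be made by a separate method, and without the C5 ketone the fluoride displacement used here is not available. The aryne precursor must be installed on an advanced, stereodefined intermediate. Simple O-arylation by protonation of the C5 anion competes with acyl transfer, more so for an α-branched acyl group, and the aryne can undergo an ene reaction with the isopropenyl group.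
- Comparison: the chosen route installs the ketone by acylation of a position-defined aryllithium and uses that same ketone to close ring B.

Key step: step 7

Remark: benzofuran locants (O1, C2, C3, C3a, C4 to C7, C7a) are used for the corresponding atoms of open-chain precursors, and primed locants for the pyrone. The alkene geometry of 20 has no influence on step 12; the (Z) isomer is drawn. MOM is methoxymethyl and BOM is benzyloxymethyl.

## Route

Step 1
Reactants: 1 methyl (R)-glycidate [methyl (2R)-oxirane-2-carboxylate]
Product: 2 (R)-2-(oxiran-2-yl)propan-2-ol
Conditions: MeMgCl (2.3 equiv), THF, −78 → −30 °C; aq. NH4Cl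
Reagents that add atoms: methylmagnesium chloride, C[Mg]Cl
Why: Twofold Grignard addition to the ester gives the tertiary carbinol; a terminal epoxide should not be opened by a Grignard reagent at low temperature without copper, and no bond at the stereocentre changes, so (R) is carried over.

Step 2
Reactants: 2 (R)-2-(oxiran-2-yl)propan-2-ol
Product: 3 (R)-2-{2-[(benzyloxy)methoxy]propan-2-yl}oxirane
Conditions: BnOCH2Cl, i-Pr2NEt, CH2Cl2, 0 → 40 °C
Reagents that add atoms: benzyl chloromethyl ether, ClCOCc1ccccc1
Why: Alkoxymethylation with a chloromethyl ether and a tertiary amine needs no free alkoxide, so the Payne rearrangement open to a 2,3-epoxy alkoxide is avoided; the acetal cannot migrate to a neighbouring alkoxide in step 7 and is later removed by hydrogenolysis.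

Step 3
Reactants: 4 5-fluororesorcinol (5-fluorobenzene-1,3-diol)
Product: 5 1-fluoro-3,5-bis(methoxymethoxy)benzene
Conditions: MeOCH2Cl, i-Pr2NEt, CH2Cl2, 0 °C → rt
Reagents that add atoms: chloromethyl methyl ether, COCCl
Why: Standard formation of phenolic MOM ethers; these acetals direct the lithiation of step 4 and withstand all later basic and organometallic steps.

Step 4
Reactants: 5 1-fluoro-3,5-bis(methoxymethoxy)benzene
Product: 7 2-bromo-5-fluoro-1,3-bis(methoxymethoxy)benzene, via [4-fluoro-2,6-bis(methoxymethoxy)phenyl]lithium 6 (not isolated)
Conditions: n-BuLi, THF, −78 → −30 °C; BrCCl2CCl2Br, −78 °C → rt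
Reagents that add atoms: 1,2-dibromo-1,1,2,2-tetrachloroethane, BrC(Cl)(Cl)C(Cl)(Cl)Br
Why: Directed ortho-metalation: n-BuLi should remove the hydrogen between the two acetal oxygens under double chelation to give 6, which has no ortho fluorine and cannot lose LiF; halophilic attack on the dibromide then puts bromine at the future C5.

Step 5
Reactants: 7 2-bromo-5-fluoro-1,3-bis(methoxymethoxy)benzene and 3 (R)-2-{2-[(benzyloxy)methoxy]propan-2-yl}oxirane
Product: 9 (R)-3-[(benzyloxy)methoxy]-1-[3-bromo-6-fluoro-2,4-bis(methoxymethoxy)phenyl]-3-methylbutan-2-ol, via [3-bromo-6-fluoro-2,4-bis(methoxymethoxy)phenyl]lithium 8 (not isolated)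
Conditions: LiN(i-Pr)2, THF, −78 °C; then 3, BF3·OEt2, −78 °C
Reagents that add atoms: none
Why: The amide base does not exchange bromine and removes one of the two equivalent ring hydrogens, each flanked by fluorine and an acetal oxygen; 8 is kept at −78 °C to prevent loss of LiF, and the BF3-activated epoxide is opened at its unsubstituted carbon (Lewis-acid-promoted epoxide opening by an organolithium), so the stereocentre is not attacked and stays (R).

Step 6
Reactants: 9 (R)-3-[(benzyloxy)methoxy]-1-[3-bromo-6-fluoro-2,4-bis(methoxymethoxy)phenyl]-3-methylbutan-2-ol and 10 N-methoxy-N,2-dimethylpropanamide (Weinreb amide of isobutyric acid)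
Product: 12 1-{3-[(2R)-3-[(benzyloxy)methoxy]-2-hydroxy-3-methylbutyl]-4-fluoro-2,6-bis(methoxymethoxy)phenyl}-2-methylpropan-1-one, via O,C-dilithio species 11 (not isolated)
Conditions: MeLi (1.0 equiv), then t-BuLi (2.1 equiv), THF, −78 °C; 10, −78 → 0 °C; aq. NH4Cl
Reagents that add atoms: none
Why: MeLi takes the hydroxyl proton, bromine–lithium exchange with t-BuLi gives 11, and the Weinreb ketone synthesis stops at the chelated tetrahedral adduct, which the alkoxide does not attack; work-up should release the ketone and the free hydroxyl together, so no oxidation is needed next to the secondary alcohol.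

Step 7
Reactants: 12 1-{3-[(2R)-3-[(benzyloxy)methoxy]-2-hydroxy-3-methylbutyl]-4-fluoro-2,6-bis(methoxymethoxy)phenyl}-2-methylpropan-1-one
Product: 14 1-[(2R)-2-{2-[(benzyloxy)methoxy]propan-2-yl}-4,6-bis(methoxymethoxy)-2,3-dihydro-1-benzofuran-5-yl]-2-methylpropan-1-one, via potassium alkoxide 13 (not isolated)
Conditions: KN(SiMe3)2 (1.05 equiv), THF, 0 → 45 °C
Reagents that add atoms: none
Why: Intramolecular nucleophilic aromatic substitution by addition–elimination: KN(SiMe3)2 forms alkoxide 13, which adds to the fluorine-bearing C7a to give a Meisenheimer complex whose charge on C7, C3a and C5 is taken up by the C5 carbonyl, and loss of fluoride then forms the C7a–O1 bond. The closest known reaction type is the base-mediated cyclisation of 2-(2-fluoroaryl)ethanols bearing a para carbonyl group to 2,3-dihydrobenzofurans. Ring B closes in the 5-exo-trig mode at the ipso carbon. No new stereocentre is formed; the C2 configuration comes from epoxide 3 and is kept because no bond at C2 is made or broken. The step needs chemoselectivity only: the tertiary oxygen is an acetal that cannot migrate to the neighbouring alkoxide, so only the secondary oxygen can reach C7a, and the ketone is shielded from addition by its two ortho substituents. The alkoxy groups at C4 and C6 are meta to C7a, so they do not donate to the site of attack and help inductively. The twist of the ketone out of the ring plane and reversible enolisation of the isobutyryl group lower the rate, which is why about one equivalent of base, a potassium counter-ion and gentle warming are chosen.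

Step 8
Reactants: 14 1-[(2R)-2-{2-[(benzyloxy)methoxy]propan-2-yl}-4,6-bis(methoxymethoxy)-2,3-dihydro-1-benzofuran-5-yl]-2-methylpropan-1-one
Product: 15 1-[(2R)-2-(2-hydroxypropan-2-yl)-4,6-bis(methoxymethoxy)-2,3-dihydro-1-benzofuran-5-yl]-2-methylpropan-1-one
Conditions: H2 (1 atm), Pd/C, EtOAc, rt
Reagents that add atoms: none
Why: Hydrogenolysis of the benzyl C–O bond leaves a hemiformal that loses formaldehyde; the aryl MOM ethers, the hindered ketone and the ring ether should not be affected, and no alkene is present yet.

Step 9
Reactants: 15 1-[(2R)-2-(2-hydroxypropan-2-yl)-4,6-bis(methoxymethoxy)-2,3-dihydro-1-benzofuran-5-yl]-2-methylpropan-1-one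
Product: 16 1-[(2R)-4,6-bis(methoxymethoxy)-2-(prop-1-en-2-yl)-2,3-dihydro-1-benzofuran-5-yl]-2-methylpropan-1-one
Conditions: Burgess reagent (MeO2CN–SO2NEt3 inner salt), toluene, 60 °C
Reagents that add atoms: none
Why: Burgess dehydration, a syn elimination through the sulfamate ester; the six methyl hydrogens are favoured statistically and sterically over the single hindered C2 hydrogen, as in related dehydrations of 2-(2-hydroxypropan-2-yl)dihydrobenzofurans, so the isopropenyl group should form with C2 untouched.

Step 10
Reactants: 16 1-[(2R)-4,6-bis(methoxymethoxy)-2-(prop-1-en-2-yl)-2,3-dihydro-1-benzofuran-5-yl]-2-methylpropan-1-one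
Product: 18 1-[(2R)-4,6-dihydroxy-2-(prop-1-en-2-yl)-2,3-dihydro-1-benzofuran-5-yl]-2-methylpropan-1-one, via bis(trimethylsilyl) ether 17 (not isolated)
Conditions: Me3SiOTf, 2,2'-bipyridyl, MeCN, 0 °C → rt; then H2O
Reagents that add atoms: none
Why: Cleavage of aryl MOM ethers by the silyl triflate–bipyridyl pair passes through the aryl silyl ethers 17, hydrolysed on adding water; no protic acid is present, which protects the allylic aryl ether and the alkene from ionisation and hydration.

Step 11
Reactants: 19 3-pentanone
Product: 20 (Z)-3-(trimethylsilyloxy)pent-2-ene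
Conditions: Me3SiCl, NaI, Et3N, MeCN, rt
Reagents that add atoms: chlorotrimethylsilane, C[Si](C)(C)Cl
Why: Silyl enol ether formation with iodotrimethylsilane made in the flask; the ketone is symmetrical, so there is no regiochemical question.

Step 12
Reactants: 20 (Z)-3-(trimethylsilyloxy)pent-2-ene and 21 malonyl dichloride
Product: 22 6-ethyl-4-hydroxy-5-methyl-2H-pyran-2-one
Conditions: Et2O, −78 °C → rt
Reagents that add atoms: none
Why: Pyrone synthesis from a silyl enol ether and malonyl dichloride: C-acylation at the enol carbon with loss of the silyl chloride, then O-acylation of the enolised ketone by the second acid chloride closes the lactone, which tautomerises to the 4-hydroxy-2-pyrone.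

Step 13
Reactants: 18 1-[(2R)-4,6-dihydroxy-2-(prop-1-en-2-yl)-2,3-dihydro-1-benzofuran-5-yl]-2-methylpropan-1-one and 22 6-ethyl-4-hydroxy-5-methyl-2H-pyran-2-one
Product: 25 3-{[(2R)-4,6-dihydroxy-5-(2-methylpropanoyl)-2-(prop-1-en-2-yl)-2,3-dihydro-1-benzofuran-7-yl]methyl}-6-ethyl-4-hydroxy-5-methyl-2H-pyran-2-one (target), via pyrone Mannich base 23 (not isolated), via methylidene pyrandione 24 (not isolated)
Conditions: 22, Me2N=CH2+ I−, MeCN, rt; then 18, 50 °C
Reagents that add atoms: N,N-dimethylmethylideneammonium iodide (Eschenmoser's salt), C=[N+](C)C.[I-]
Why: Mannich reaction of the pyrone at C3' gives 23, which loses dimethylamine to the acceptor 24; C7 of 18, the only unsubstituted ring position and activated by O1 and the C6 hydroxyl, adds in a Friedel–Crafts-type conjugate addition, and 22 is converted to 23 before 18 is added to limit symmetrical bis-adducts.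

## Compound list

1 | methyl (R)-glycidate | COC(=O)[C@H]1CO1 | starting material
2 | (R)-2-(oxiran-2-yl)propan-2-ol | CC(C)(O)[C@H]1CO1 | intermediate
3 | (R)-2-{2-[(benzyloxy)methoxy]propan-2-yl}oxirane | CC(C)(OCOCc1ccccc1)[C@H]1CO1 | intermediate
4 | 5-fluororesorcinol | Oc1cc(O)cc(F)c1 | starting material
5 | 1-fluoro-3,5-bis(methoxymethoxy)benzene | COCOc1cc(F)cc(OCOC)c1 | intermediate
6 | [4-fluoro-2,6-bis(methoxymethoxy)phenyl]lithium | [Li]c1c(OCOC)cc(F)cc1OCOC | intermediate (not isolated)
7 | 2-bromo-5-fluoro-1,3-bis(methoxymethoxy)benzene | COCOc1cc(F)cc(OCOC)c1Br | intermediate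
8 | [3-bromo-6-fluoro-2,4-bis(methoxymethoxy)phenyl]lithium | [Li]c1c(F)cc(OCOC)c(Br)c1OCOC | intermediate (not isolated)
9 | (R)-3-[(benzyloxy)methoxy]-1-[3-bromo-6-fluoro-2,4-bis(methoxymethoxy)phenyl]-3-methylbutan-2-ol | CC(C)(OCOCc1ccccc1)[C@H](O)Cc1c(F)cc(OCOC)c(Br)c1OCOC | intermediate
10 | N-methoxy-N,2-dimethylpropanamide | CC(C)C(=O)N(C)OC | starting material
11 | O,C-dilithio species from 9 (lithium alkoxide, aryllithium at the future C5) | CC(C)(OCOCc1ccccc1)[C@H]([O-])Cc1c(F)cc(OCOC)c([Li])c1OCOC.[Li+] | intermediate (not isolated)
12 | 1-{3-[(2R)-3-[(benzyloxy)methoxy]-2-hydroxy-3-methylbutyl]-4-fluoro-2,6-bis(methoxymethoxy)phenyl}-2-methylpropan-1-one | CC(C)(OCOCc1ccccc1)[C@H](O)Cc1c(F)cc(OCOC)c(C(=O)C(C)C)c1OCOC | intermediate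
13 | potassium alkoxide of 12 | CC(C)(OCOCc1ccccc1)[C@H]([O-])Cc1c(F)cc(OCOC)c(C(=O)C(C)C)c1OCOC.[K+] | intermediate (not isolated)
14 | 1-[(2R)-2-{2-[(benzyloxy)methoxy]propan-2-yl}-4,6-bis(methoxymethoxy)-2,3-dihydro-1-benzofuran-5-yl]-2-methylpropan-1-one | CC(C)(OCOCc1ccccc1)[C@H]1Cc2c(OCOC)c(C(=O)C(C)C)c(OCOC)cc2O1 | intermediate
15 | 1-[(2R)-2-(2-hydroxypropan-2-yl)-4,6-bis(methoxymethoxy)-2,3-dihydro-1-benzofuran-5-yl]-2-methylpropan-1-one | CC(C)(O)[C@H]1Cc2c(OCOC)c(C(=O)C(C)C)c(OCOC)cc2O1 | intermediate
16 | 1-[(2R)-4,6-bis(methoxymethoxy)-2-(prop-1-en-2-yl)-2,3-dihydro-1-benzofuran-5-yl]-2-methylpropan-1-one | C=C(C)[C@H]1Cc2c(OCOC)c(C(=O)C(C)C)c(OCOC)cc2O1 | intermediate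
17 | 1-[(2R)-2-(prop-1-en-2-yl)-4,6-bis(trimethylsilyloxy)-2,3-dihydro-1-benzofuran-5-yl]-2-methylpropan-1-one | C=C(C)[C@H]1Cc2c(O[Si](C)(C)C)c(C(=O)C(C)C)c(O[Si](C)(C)C)cc2O1 | intermediate (not isolated)
18 | 1-[(2R)-4,6-dihydroxy-2-(prop-1-en-2-yl)-2,3-dihydro-1-benzofuran-5-yl]-2-methylpropan-1-one | C=C(C)[C@H]1Cc2c(O)c(C(=O)C(C)C)c(O)cc2O1 | intermediate
19 | 3-pentanone | CCC(=O)CC | starting material
20 | (Z)-3-(trimethylsilyloxy)pent-2-ene | C/C=C(/CC)O[Si](C)(C)C | intermediate
21 | malonyl dichloride | O=C(Cl)CC(=O)Cl | starting material
22 | 6-ethyl-4-hydroxy-5-methyl-2H-pyran-2-one | CCc1oc(=O)cc(O)c1C | intermediate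
23 | 3-[(dimethylamino)methyl]-6-ethyl-4-hydroxy-5-methyl-2H-pyran-2-one | CCc1oc(=O)c(CN(C)C)c(O)c1C | intermediate (not isolated)
24 | 6-ethyl-5-methyl-3-methylidene-2H-pyran-2,4(3H)-dione | CCC1=C(C)C(=O)C(=C)C(=O)O1 | intermediate (not isolated)
25 | 3-{[(2R)-4,6-dihydroxy-5-(2-methylpropanoyl)-2-(prop-1-en-2-yl)-2,3-dihydro-1-benzofuran-7-yl]methyl}-6-ethyl-4-hydroxy-5-methyl-2H-pyran-2-one | C=C(C)[C@H]1Cc2c(O)c(C(=O)C(C)C)c(O)c(Cc3c(O)c(C)c(CC)oc3=O)c2O1 | target

## Step count and least certain steps

Total step count: 13. Longest linear sequence: 9 steps (steps 3 to 10 and 13 from 4; equally steps 1, 2, 5 to 10 and 13 from 1).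

**Step 7 (key step).** What may go wrong: addition of the alkoxide to C7a is slowed because the two ortho acetal groups turn the carbonyl out of the ring plane, and reversible enolisation of the isobutyryl group by the base removes the remaining activation, so that the substrate is recovered or degrades on forcing. The fallback sets out from 9. Bromine–lithium exchange as in step 6, followed by DMF, gives the benzaldehyde F1, whose formyl group stays coplanar with ring A and has no α-hydrogen. The same alkoxide closure (K2CO3 in DMF, or KN(SiMe3)2 in THF) should then give the dihydrobenzofuran aldehyde F2 more easily. Addition of i-PrMgCl in the presence of CeCl3 gives the carbinol F3 as a mixture of epimers at the new carbinol carbon, and Dess–Martin oxidation leads to 14, where the route is rejoined.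

**Step 4.** What may go wrong: metalation next to fluorine instead of between the two acetal oxygens, followed by loss of LiF from the misplaced aryllithium on warming. The fallback sets out from 4. Iodination with I2 and NaHCO3 in water, which takes resorcinols at the position between the hydroxyls, gives 5-fluoro-2-iodobenzene-1,3-diol F4. Acetal protection as in step 3 gives the iodide F5, which stands in for 7 in step 5 and gives the iodo alcohol F6. Iodine–lithium exchange and acylation with 10 as in step 6 come back to the route at 12.

**Step 6.** What may go wrong: slow acyl transfer to the doubly ortho-substituted aryllithium, so that proton transfer from the acidic ring hydrogen next to fluorine (loss of bromine without acylation) or demethoxylation of the amide takes over. The fallback sets out from 9. Silylation with Et3SiCl and imidazole gives the silyl ether F7. Bromine–lithium exchange and addition to isobutyraldehyde, which is fast at −78 °C, give the benzylic alcohol F8. Dess–Martin oxidation, now possible because the secondary oxygen is blocked, gives the ketone F9, and HF·pyridine removes the silyl group to give 12.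

**Step 9.** What may go wrong: elimination towards C2, which would form an enol ether and destroy the stereocentre, or ionisation of the tertiary centre with rearrangement. The fallback sets out from 15. 1-Chloro-N,N,2-trimethylprop-1-en-1-amine converts the alcohol under neutral conditions into the tertiary chloride F10. KOt-Bu in THF then removes HCl in an anti-periplanar E2 elimination in which the bulky base takes a methyl hydrogen, and the route is rejoined at 16.

**Step 13.** What may go wrong: self-condensation of the pyrone (two pyrone units on one methylene), double reaction of the iminium salt, and slow conjugate addition of the hydrogen-bonded phenol. The fallback sets out from 18 and reverses the roles. Compound 18 is aminomethylated at C7 with the same iminium salt to the phenolic Mannich base F11, which is isolated and then heated with 22 in toluene. Thermal loss of dimethylamine gives an ortho-quinone methide on ring A that is trapped by C3' of 22, giving 25.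

## Further compounds

F1 | step 7 | 3-[(2R)-3-[(benzyloxy)methoxy]-2-hydroxy-3-methylbutyl]-4-fluoro-2,6-bis(methoxymethoxy)benzaldehyde | CC(C)(OCOCc1ccccc1)[C@H](O)Cc1c(F)cc(OCOC)c(C=O)c1OCOC
F2 | step 7 | (2R)-2-{2-[(benzyloxy)methoxy]propan-2-yl}-4,6-bis(methoxymethoxy)-2,3-dihydro-1-benzofuran-5-carbaldehyde | CC(C)(OCOCc1ccccc1)[C@H]1Cc2c(OCOC)c(C=O)c(OCOC)cc2O1
F3 | step 7 | 1-[(2R)-2-{2-[(benzyloxy)methoxy]propan-2-yl}-4,6-bis(methoxymethoxy)-2,3-dihydro-1-benzofuran-5-yl]-2-methylpropan-1-ol (both carbinol epimers) | CC(C)(OCOCc1ccccc1)[C@H]1Cc2c(OCOC)c(C(O)C(C)C)c(OCOC)cc2O1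
F4 | step 4 | 5-fluoro-2-iodobenzene-1,3-diol | Oc1cc(F)cc(O)c1I
F5 | step 4 | 5-fluoro-2-iodo-1,3-bis(methoxymethoxy)benzene | COCOc1cc(F)cc(OCOC)c1I
F6 | step 4 | (R)-3-[(benzyloxy)methoxy]-1-[6-fluoro-3-iodo-2,4-bis(methoxymethoxy)phenyl]-3-methylbutan-2-ol | CC(C)(OCOCc1ccccc1)[C@H](O)Cc1c(F)cc(OCOC)c(I)c1OCOC
F7 | step 6 | {[(2R)-3-[(benzyloxy)methoxy]-1-[3-bromo-6-fluoro-2,4-bis(methoxymethoxy)phenyl]-3-methylbutan-2-yl]oxy}triethylsilane | CC(C)(OCOCc1ccccc1)[C@H](O[Si](CC)(CC)CC)Cc1c(F)cc(OCOC)c(Br)c1OCOC
F8 | step 6 | 1-{3-[(2R)-3-[(benzyloxy)methoxy]-3-methyl-2-(triethylsilyloxy)butyl]-4-fluoro-2,6-bis(methoxymethoxy)phenyl}-2-methylpropan-1-ol (both carbinol epimers) | CC(C)(OCOCc1ccccc1)[C@H](O[Si](CC)(CC)CC)Cc1c(F)cc(OCOC)c(C(O)C(C)C)c1OCOC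
F9 | step 6 | 1-{3-[(2R)-3-[(benzyloxy)methoxy]-3-methyl-2-(triethylsilyloxy)butyl]-4-fluoro-2,6-bis(methoxymethoxy)phenyl}-2-methylpropan-1-one | CC(C)(OCOCc1ccccc1)[C@H](O[Si](CC)(CC)CC)Cc1c(F)cc(OCOC)c(C(=O)C(C)C)c1OCOC
F10 | step 9 | 1-[(2R)-2-(2-chloropropan-2-yl)-4,6-bis(methoxymethoxy)-2,3-dihydro-1-benzofuran-5-yl]-2-methylpropan-1-one | CC(C)(Cl)[C@H]1Cc2c(OCOC)c(C(=O)C(C)C)c(OCOC)cc2O1
F11 | step 13 | 1-[(2R)-7-[(dimethylamino)methyl]-4,6-dihydroxy-2-(prop-1-en-2-yl)-2,3-dihydro-1-benzofuran-5-yl]-2-methylpropan-1-one | C=C(C)[C@H]1Cc2c(O)c(C(=O)C(C)C)c(O)c(CN(C)C)c2O1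
A1 | alternative 1 | 3-{[(2R)-4-ethoxy-6-hydroxy-2-[2-(triethylsilyloxy)propan-2-yl]-2,3-dihydro-1-benzofuran-7-yl]methyl}-6-ethyl-4-methoxy-5-methyl-2H-pyran-2-one | CC(C)(O[Si](CC)(CC)CC)[C@H]1Cc2c(OCC)cc(O)c(Cc3c(OC)c(C)c(CC)oc3=O)c2O1
A2 | alternative 2 | 3-{[(2R)-6-hydroxy-4-(methoxymethoxy)-5-(2-methylpropanoyl)-2-(prop-1-en-2-yl)-2,3-dihydro-1-benzofuran-7-yl]methyl}-6-ethyl-4-hydroxy-5-methyl-2H-pyran-2-one | C=C(C)[C@H]1Cc2c(OCOC)c(C(=O)C(C)C)c(O)c(Cc3c(O)c(C)c(CC)oc3=O)c2O1
A3 | alternative 3 | 1-[(2R)-6-hydroxy-4-(methoxymethoxy)-2-(prop-1-en-2-yl)-2,3-dihydro-1-benzofuran-5-yl]-2-methylpropan-1-one | C=C(C)[C@H]1Cc2c(OCOC)c(C(=O)C(C)C)c(O)cc2O1
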